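**Plan**

1. Cuts: after removal of seven O-benzyl groups, ring C of the eriodictyol half is opened at C4–C4a and O1–C8a (β-hydroxy acyl unit + aryne), then at C2–C3 (aldol). The naringenin half is cut at C2″–aryl (conjugate arylation of a chromone) and at C8″–CH2 (Negishi coupling).
2. Enabling feature: ring A carries oxygen at C5, next to C4a, and at C7. It is therefore a 3,5-dioxygenated benzyne whose 3-alkoxy group sends an O-nucleophile to C8a and leaves the carbanion on C4a, while O1–C2–C3–C4 is an aldol unit.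
3. Forward: rings D/F are made first as an 8-iodochromone. The C3–C4 two-carbon arm is coupled to C8″ and loaded on an oxazolidinone, an aldol adds C2 with ring B, and arylation turns the chromone into the flavanone (ring E). The aryne annulation then attaches ring A to O1 and closes ring C; hydrogenolysis ends the route.
4. Stereochemistry: C2 and C3 (R,R; 2,3-cis) come from the Evans syn aldol under control of (R)-4-benzyloxazolidinone and pass through a ring closure that breaks no bond at either centre. C2″ (S) comes from the chiral diphosphine on rhodium. The auxiliary, absent from the target, leaves as the nucleofuge of the ring closure.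

Key step: step 10

Locants and ring letters: unprimed locants and rings A (benzo), C (pyranone), B (catechol) belong to the eriodictyol half; double-primed locants and rings D (benzo), F (pyranone), E (4-hydroxyphenyl) belong to the naringenin half.

Assumption: the descriptors are taken as drawn, (2R,3R) and (2″S); with the priorities O1 > aryl > C3 at C2 and C4 > C2 > aryl at C3 this is the 2,3-cis diastereomer, the less stable one, so it is made and kept under kinetic control (no base or strong acid after ring C exists).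

**Route**

Step 1
Reactants: 1 3,5-bis(benzyloxy)phenol
Product: 2 2-bromo-3,5-bis(benzyloxy)phenol
Conditions: NBS (1.0 equiv), CH2Cl2, −78 → −30 °C
Reagents that add atoms: N-bromosuccinimide, O=C1CCC(=O)N1Br
Why: Electrophilic aromatic bromination of a 3,5-dialkoxyphenol at low temperature should favour the position ortho to the free hydroxyl (hydrogen-bonded delivery, two equivalent sites) over the more hindered site between the two benzyloxy groups, the para isomer being removed by chromatography.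

Step 2
Reactants: 2 2-bromo-3,5-bis(benzyloxy)phenol
Product: 5 3,5-bis(benzyloxy)-2-(trimethylsilyl)phenyl trifluoromethanesulfonate, via aryl silyl ether 3 (not isolated), via lithium phenoxide 4 (not isolated)
Conditions: (Me3Si)2NH, THF, 70 °C, then evaporation; n-BuLi, THF, −100 °C; Tf2O, −100 → −78 °C
Reagents that add atoms: hexamethyldisilazane, C[Si](C)(C)N[Si](C)(C)C; trifluoromethanesulfonic anhydride, O=S(=O)(OS(=O)(=O)C(F)(F)F)C(F)(F)F; n-butyllithium, [Li]CCCC (lithium in 4 only)
Why: O-silylation, bromine–lithium exchange, retro-Brook 1,3-migration of silicon from oxygen to carbon and triflation of the phenoxide is the standard sequence to ortho-silylaryl triflate aryne precursors and places silicon between the triflate carbon and a benzyloxy carbon.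

Step 3
Reactants: 6 1-[2,4-bis(benzyloxy)-6-hydroxyphenyl]ethanone
Product: 7 1-[4,6-bis(benzyloxy)-2-hydroxy-3-iodophenyl]ethanone
Conditions: NIS (1.05 equiv), CF3CO2H (cat.), MeCN, 0 → 23 °C
Reagents that add atoms: N-iodosuccinimide, O=C1CCC(=O)N1I
Why: Electrophilic iodination of a 2-hydroxy-4,6-dialkoxyacetophenone should go ortho to the only free (chelated) phenol, the carbon that becomes C8″, and not to the more hindered site between the two benzyloxy groups.

Step 4
Reactants: 7 1-[4,6-bis(benzyloxy)-2-hydroxy-3-iodophenyl]ethanone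
Product: 9 5,7-bis(benzyloxy)-8-iodo-4H-chromen-4-one, via enaminone 8 (not isolated)
Conditions: Me2NCH(OMe)2, toluene, 95 °C; then 2 M aq. HCl, CH2Cl2, 40 °C
Reagents that add atoms: N,N-dimethylformamide dimethyl acetal, COC(OC)N(C)C
Why: Condensation at the acetyl methyl group gives the enaminone, and acid-induced addition of the phenol with loss of dimethylamine is the standard chromone synthesis; because the free phenol is the one next to iodine, iodine ends up at C8″.

Step 5
Reactants: 9 5,7-bis(benzyloxy)-8-iodo-4H-chromen-4-one; 10 (2-tert-butoxy-2-oxoethyl)zinc bromide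
Product: 11 tert-butyl 2-[5,7-bis(benzyloxy)-4-oxo-4H-chromen-8-yl]acetate
Conditions: Pd2(dba)3 (2.5 mol %), XPhos (10 mol %), THF, 23 → 50 °C
Reagents that add atoms: none
Why: Negishi-type α-arylation with a Reformatsky reagent (oxidative addition of zerovalent palladium into C8″–I, transmetalation of the zinc enolate, reductive elimination) forms the aryl–CH2 bond under neutral conditions that spare the chromone.

Step 6
Reactants: 11 tert-butyl 2-[5,7-bis(benzyloxy)-4-oxo-4H-chromen-8-yl]acetate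
Product: 12 2-[5,7-bis(benzyloxy)-4-oxo-4H-chromen-8-yl]acetic acid
Conditions: CF3CO2H/CH2Cl2 (1:3), 0 °C
Reagents that add atoms: none
Why: Acidolysis of the tert-butyl ester (loss of isobutene) at 0 °C should leave the aryl benzyl ethers and the chromone untouched.

Step 7
Reactants: 12 2-[5,7-bis(benzyloxy)-4-oxo-4H-chromen-8-yl]acetic acid; 13 (R)-4-benzyl-1,3-oxazolidin-2-one
Product: 15 (R)-4-benzyl-3-{[5,7-bis(benzyloxy)-4-oxo-4H-chromen-8-yl]acetyl}-1,3-oxazolidin-2-one, via mixed pivalic anhydride 14 (not isolated)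
Conditions: t-BuCOCl, Et3N, THF, −20 °C; then 13, LiCl, −20 → 23 °C
Reagents that add atoms: pivaloyl chloride, CC(C)(C)C(=O)Cl (atoms in 14 only)
Why: N-Acylation of the oxazolidinone by the mixed anhydride under LiCl/amine activation is a standard imide synthesis and avoids the strong bases that would attack the chromone.

Step 8
Reactants: 15 (R)-4-benzyl-3-{[5,7-bis(benzyloxy)-4-oxo-4H-chromen-8-yl]acetyl}-1,3-oxazolidin-2-one; 16 3,4-bis(benzyloxy)benzaldehyde
Product: 19 (R)-4-benzyl-3-[(2R,3R)-3-[3,4-bis(benzyloxy)phenyl]-2-[5,7-bis(benzyloxy)-4-oxo-4H-chromen-8-yl]-3-hydroxypropanoyl]-1,3-oxazolidin-2-one, via boron enolate 17 (not isolated), via boron aldolate 18 (not isolated)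
Conditions: n-Bu2BOTf (2.2 equiv, the second equivalent ties up the chromone carbonyl), i-Pr2NEt (2.6 equiv), CH2Cl2, −78 → 0 °C; 16, −78 → −10 °C; pH 7 buffer, MeOH, 30% H2O2, 0 °C
Reagents that add atoms: dibutylboron triflate, CCCCB(CCCC)OS(=O)(=O)C(F)(F)F (atoms in 17 and 18 only)
Why: Evans syn aldol: the Z-dibutylboron enolate reacts through a Zimmerman–Traxler chair with the auxiliary carbonyl dipole opposed and the aldehyde approaching anti to the benzyl group, which sets the future C3 (R) and C2 (R) as the syn pair that maps onto the 2,3-cis ring.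

Step 9
Reactants: 19 (R)-4-benzyl-3-[(2R,3R)-3-[3,4-bis(benzyloxy)phenyl]-2-[5,7-bis(benzyloxy)-4-oxo-4H-chromen-8-yl]-3-hydroxypropanoyl]-1,3-oxazolidin-2-one; 20 [4-(benzyloxy)phenyl]boronic acid
Product: 21 (R)-4-benzyl-3-[(2R,3R)-3-[3,4-bis(benzyloxy)phenyl]-2-[(2S)-5,7-bis(benzyloxy)-2-[4-(benzyloxy)phenyl]-4-oxochroman-8-yl]-3-hydroxypropanoyl]-1,3-oxazolidin-2-one
Conditions: [Rh(OH)(cod)]2 (3 mol %), (S)-MeO-F12-BIPHEP [(S)-2,2′-bis[bis(3,4,5-trifluorophenyl)phosphino]-6,6′-dimethoxy-1,1′-biphenyl] (6.6 mol %), 20 (3 equiv), toluene/H2O (10:1), 25 °C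
Reagents that add atoms: none
Why: Hayashi–Miyaura asymmetric 1,4-addition of the arylboronic acid to the chromone: the aryl–rhodium species adds to C2″ on the face chosen by the chiral diphosphine (2″S wanted), the electron-poor ligand disfavouring 1,2-addition, and the ligand enantiomer is to be confirmed on ester 11 as a model and inverted if needed.

Step 10
Reactants: 21 (R)-4-benzyl-3-[(2R,3R)-3-[3,4-bis(benzyloxy)phenyl]-2-[(2S)-5,7-bis(benzyloxy)-2-[4-(benzyloxy)phenyl]-4-oxochroman-8-yl]-3-hydroxypropanoyl]-1,3-oxazolidin-2-one; 5 3,5-bis(benzyloxy)-2-(trimethylsilyl)phenyl trifluoromethanesulfonate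
Product: 23 (2R,3R)-5,7-bis(benzyloxy)-2-[3,4-bis(benzyloxy)phenyl]-3-[(2S)-5,7-bis(benzyloxy)-2-[4-(benzyloxy)phenyl]-4-oxochroman-8-yl]chroman-4-one, via aryne 22 (not isolated)
Conditions: 5 (2.0 equiv, syringe pump), Bu4N[Ph3SiF2] (2.5 equiv), toluene/THF (4:1), 25 °C
Reagents that add atoms: none
Why: Proposed new method: fluoride unmasks 3,5-bis(benzyloxy)benzyne 22, the C2 hydroxyl of 21 adds to its terminus remote from the 3-benzyloxy group, and the aryl carbanion so placed on the carbon flanked by O-benzyl (future C4a) attacks the exocyclic imide carbonyl six atoms away, the oxazolidinone leaving with the hydroxyl proton. The closest known reaction type is the fluoride-induced aryne coupling–cyclisation of salicylates and anthranilates to xanthones and acridones (O- or N-arylation followed by acyl capture of the aryl anion) together with aryne insertion into amide C–N bonds; it has not been shown for an aliphatic β-hydroxy imide. Ring C closes by 6-exo-trig addition–elimination that forms C4–C4a, the O1–C8a ether bond being made first without closing a ring. No stereocentre is created: C2 and C3 keep the configuration set in step 8 because no bond to them is broken and the medium is aprotic and only weakly basic, so the less stable 2,3-cis ring is obtained kinetically. The step needs O-attack at the right aryne carbon, which the 3-alkoxy substituent (the C5 oxygen of the target) secures by polarising and distorting the triple bond, and acyl capture faster than proton transfer to the carbanion, which the activated N-acyl carbonyl in six-membered reach, the absence of other proton donors and the slow release of the aryne are meant to secure. Material that takes the proton-transfer branch is the aryl ether that the fallback converts to 23.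

Step 11
Reactants: 23 (2R,3R)-5,7-bis(benzyloxy)-2-[3,4-bis(benzyloxy)phenyl]-3-[(2S)-5,7-bis(benzyloxy)-2-[4-(benzyloxy)phenyl]-4-oxochroman-8-yl]chroman-4-one
Product: 24 (2R,3R)-2-(3,4-dihydroxyphenyl)-5,7-dihydroxy-3-[(2S)-5,7-dihydroxy-2-(4-hydroxyphenyl)-4-oxochroman-8-yl]chroman-4-one
Conditions: H2 (1 atm), 10% Pd/C, EtOAc/MeOH (1:1), 23 °C
Reagents that add atoms: none
Why: Hydrogenolysis of the seven aryl benzyl ethers under neutral conditions should free all phenols without enolising C3 (cis kept) or opening either pyranone ring by retro-oxa-Michael reaction.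

**Compound list**

1 | 3,5-bis(benzyloxy)phenol | Oc1cc(OCc2ccccc2)cc(OCc2ccccc2)c1 | starting material
2 | 2-bromo-3,5-bis(benzyloxy)phenol | Oc1cc(OCc2ccccc2)cc(OCc2ccccc2)c1Br | intermediate
3 | [2-bromo-3,5-bis(benzyloxy)phenoxy]trimethylsilane | C[Si](C)(C)Oc1cc(OCc2ccccc2)cc(OCc2ccccc2)c1Br | intermediate (not isolated)
4 | lithium 3,5-bis(benzyloxy)-2-(trimethylsilyl)phenoxide | [Li+].[O-]c1cc(OCc2ccccc2)cc(OCc2ccccc2)c1[Si](C)(C)C | intermediate (not isolated)
5 | 3,5-bis(benzyloxy)-2-(trimethylsilyl)phenyl trifluoromethanesulfonate | C[Si](C)(C)c1c(OS(=O)(=O)C(F)(F)F)cc(OCc2ccccc2)cc1OCc1ccccc1 | intermediate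
6 | 1-[2,4-bis(benzyloxy)-6-hydroxyphenyl]ethanone | CC(=O)c1c(O)cc(OCc2ccccc2)cc1OCc1ccccc1 | starting material
7 | 1-[4,6-bis(benzyloxy)-2-hydroxy-3-iodophenyl]ethanone | CC(=O)c1c(O)c(I)c(OCc2ccccc2)cc1OCc1ccccc1 | intermediate
8 | (E)-1-[4,6-bis(benzyloxy)-2-hydroxy-3-iodophenyl]-3-(dimethylamino)prop-2-en-1-one | CN(C)/C=C/C(=O)c1c(O)c(I)c(OCc2ccccc2)cc1OCc1ccccc1 | intermediate (not isolated)
9 | 5,7-bis(benzyloxy)-8-iodo-4H-chromen-4-one | O=c1ccoc2c(I)c(OCc3ccccc3)cc(OCc3ccccc3)c12 | intermediate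
10 | (2-tert-butoxy-2-oxoethyl)zinc bromide | CC(C)(C)OC(=O)C[Zn]Br | starting material
11 | tert-butyl 2-[5,7-bis(benzyloxy)-4-oxo-4H-chromen-8-yl]acetate | CC(C)(C)OC(=O)Cc1c(OCc2ccccc2)cc(OCc2ccccc2)c2c(=O)ccoc12 | intermediate
12 | 2-[5,7-bis(benzyloxy)-4-oxo-4H-chromen-8-yl]acetic acid | OC(=O)Cc1c(OCc2ccccc2)cc(OCc2ccccc2)c2c(=O)ccoc12 | intermediate
13 | (R)-4-benzyl-1,3-oxazolidin-2-one | O=C1N[C@H](Cc2ccccc2)CO1 | starting material
14 | 2-[5,7-bis(benzyloxy)-4-oxo-4H-chromen-8-yl]acetic pivalic anhydride | CC(C)(C)C(=O)OC(=O)Cc1c(OCc2ccccc2)cc(OCc2ccccc2)c2c(=O)ccoc12 | intermediate (not isolated)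
15 | (R)-4-benzyl-3-{[5,7-bis(benzyloxy)-4-oxo-4H-chromen-8-yl]acetyl}-1,3-oxazolidin-2-one | O=C(Cc1c(OCc2ccccc2)cc(OCc2ccccc2)c2c(=O)ccoc12)N1C(=O)OC[C@H]1Cc1ccccc1 | intermediate
16 | 3,4-bis(benzyloxy)benzaldehyde | O=Cc1ccc(OCc2ccccc2)c(OCc2ccccc2)c1 | starting material
17 | (Z)-dibutylboron enolate of 15 | CCCCB(CCCC)O/C(=C\c1c(OCc2ccccc2)cc(OCc2ccccc2)c2c(=O)ccoc12)N1C(=O)OC[C@H]1Cc1ccccc1 | intermediate (not isolated)
18 | dibutylboron aldolate of 19 | O=c1ccoc2c1c(OCc1ccccc1)cc(OCc1ccccc1)c2[C@@H](C(=O)N1C(=O)OC[C@H]1Cc1ccccc1)[C@@H](OB(CCCC)CCCC)c1ccc(OCc2ccccc2)c(OCc2ccccc2)c1 | intermediate (not isolated)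
19 | (R)-4-benzyl-3-[(2R,3R)-3-[3,4-bis(benzyloxy)phenyl]-2-[5,7-bis(benzyloxy)-4-oxo-4H-chromen-8-yl]-3-hydroxypropanoyl]-1,3-oxazolidin-2-one | O=c1ccoc2c1c(OCc1ccccc1)cc(OCc1ccccc1)c2[C@@H](C(=O)N1C(=O)OC[C@H]1Cc1ccccc1)[C@@H](O)c1ccc(OCc2ccccc2)c(OCc2ccccc2)c1 | intermediate
20 | [4-(benzyloxy)phenyl]boronic acid | OB(O)c1ccc(OCc2ccccc2)cc1 | starting material
21 | (R)-4-benzyl-3-[(2R,3R)-3-[3,4-bis(benzyloxy)phenyl]-2-[(2S)-5,7-bis(benzyloxy)-2-[4-(benzyloxy)phenyl]-4-oxochroman-8-yl]-3-hydroxypropanoyl]-1,3-oxazolidin-2-one | O=C1C[C@@H](c2ccc(OCc3ccccc3)cc2)Oc2c1c(OCc1ccccc1)cc(OCc1ccccc1)c2[C@@H](C(=O)N1C(=O)OC[C@H]1Cc1ccccc1)[C@@H](O)c1ccc(OCc2ccccc2)c(OCc2ccccc2)c1 | intermediate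
22 | 3,5-bis(benzyloxy)benzyne | C1#CC(OCc2ccccc2)=CC(OCc2ccccc2)=C1 | intermediate (not isolated)
23 | (2R,3R)-5,7-bis(benzyloxy)-2-[3,4-bis(benzyloxy)phenyl]-3-[(2S)-5,7-bis(benzyloxy)-2-[4-(benzyloxy)phenyl]-4-oxochroman-8-yl]chroman-4-one | O=C1C[C@@H](c2ccc(OCc3ccccc3)cc2)Oc2c1c(OCc1ccccc1)cc(OCc1ccccc1)c2[C@H]1C(=O)c2c(OCc3ccccc3)cc(OCc3ccccc3)cc2O[C@H]1c1ccc(OCc2ccccc2)c(OCc2ccccc2)c1 | intermediate
24 | (2R,3R)-2-(3,4-dihydroxyphenyl)-5,7-dihydroxy-3-[(2S)-5,7-dihydroxy-2-(4-hydroxyphenyl)-4-oxochroman-8-yl]chroman-4-one | O=C1C[C@@H](c2ccc(O)cc2)Oc2c1c(O)cc(O)c2[C@H]1C(=O)c2c(O)cc(O)cc2O[C@H]1c1ccc(O)c(O)c1 | target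

**Step count and risks**

Total step count: 11. Longest linear sequence: 9 steps (steps 3 to 11, from acetophenone 6); the aryne precursor 5 is made in 2 steps and joins at step 10.

The three steps most likely to fail:

Step 10 (Proposed new method). Proton transfer to the aryl carbanion may outrun acyl capture, so the ether forms but ring C stays open. The aryne may instead oxidise the carbinol by hydrogen transfer, or fluoride may trigger retro-aldol cleavage or epimerisation at C3. The fallback uses known chemistry and closes ring C as an electrophile instead of through a carbanion. It sets out from 21: O-arylation of the alcohol with 5 under KF/18-crown-6 in THF (O–H insertion into the aryne) gives the aryl ether imide F1. LiOH/H2O2 in THF/H2O at 0 °C removes the auxiliary and gives the 3-aryloxy acid F2. (CF3CO)2O in CH2Cl2 at −20 → 0 °C gives the mixed trifluoroacetic anhydride F3 (not isolated), which undergoes intramolecular Friedel–Crafts acylation at either of the two equivalent positions ortho to the ether oxygen. The fallback comes back to the route at 23.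

Step 8. C–C bond formation may be slow or unselective because the boron enolate carries a di-ortho-substituted aryl group and the chromone carbonyl competes for the boron triflate, and the adduct may revert by retro-aldol cleavage on work-up. The fallback forms C2–C3 by acylation and sets the carbinol by reduction. It sets out from acid 12: the protocol of step 7 with (S)-4-benzyl-1,3-oxazolidin-2-one gives the (S)-imide F4. NaN(SiMe3)2 in THF at −78 °C and then 3,4-bis(benzyloxy)benzoyl chloride acylate the chelated Z-enolate on the face opposite the benzyl group and give the β-keto imide F5 with C3 already R. Zn(BH4)2 in CH2Cl2/Et2O at −20 °C reduces the chelated ketone to the syn alcohol F6, which has the same (2R,3R) chain as 19. The conditions of step 9 turn F6 into the flavanone F7, and the conditions of step 10 (the (S)-oxazolidinone now being expelled) bring the fallback back to the route at 23.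

Step 9. Facial selectivity or conversion in the conjugate arylation may be poor because the chromone carries a bulky stereogenic side chain at C8″ that may be mismatched with the catalyst, and a rhodium alkoxide of the free β-hydroxy imide may induce retro-aldol cleavage. The fallback changes the order of events so that the arylation meets a rigid substrate without a free hydroxyl. It sets out from 19: the conditions of step 10 give the chromone–flavanone F8, and the rhodium-catalysed arylation is then run on F8, any 2″-epimer being a separable diastereomer. The fallback comes back to the route at 23.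

**Further compounds**

F1 | step 10 | (R)-4-benzyl-3-[(2R,3R)-3-[3,4-bis(benzyloxy)phenyl]-3-[3,5-bis(benzyloxy)phenoxy]-2-[(2S)-5,7-bis(benzyloxy)-2-[4-(benzyloxy)phenyl]-4-oxochroman-8-yl]propanoyl]-1,3-oxazolidin-2-one | O=C1C[C@@H](c2ccc(OCc3ccccc3)cc2)Oc2c1c(OCc1ccccc1)cc(OCc1ccccc1)c2[C@@H](C(=O)N1C(=O)OC[C@H]1Cc1ccccc1)[C@@H](Oc1cc(OCc2ccccc2)cc(OCc2ccccc2)c1)c1ccc(OCc2ccccc2)c(OCc2ccccc2)c1
F2 | step 10 | (2R,3R)-3-[3,4-bis(benzyloxy)phenyl]-3-[3,5-bis(benzyloxy)phenoxy]-2-[(2S)-5,7-bis(benzyloxy)-2-[4-(benzyloxy)phenyl]-4-oxochroman-8-yl]propanoic acid | O=C1C[C@@H](c2ccc(OCc3ccccc3)cc2)Oc2c1c(OCc1ccccc1)cc(OCc1ccccc1)c2[C@@H](C(=O)O)[C@@H](Oc1cc(OCc2ccccc2)cc(OCc2ccccc2)c1)c1ccc(OCc2ccccc2)c(OCc2ccccc2)c1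
F3 | step 10 | mixed trifluoroacetic anhydride of acid F2 | O=C1C[C@@H](c2ccc(OCc3ccccc3)cc2)Oc2c1c(OCc1ccccc1)cc(OCc1ccccc1)c2[C@@H](C(=O)OC(=O)C(F)(F)F)[C@@H](Oc1cc(OCc2ccccc2)cc(OCc2ccccc2)c1)c1ccc(OCc2ccccc2)c(OCc2ccccc2)c1
F4 | step 8 | (S)-4-benzyl-3-{[5,7-bis(benzyloxy)-4-oxo-4H-chromen-8-yl]acetyl}-1,3-oxazolidin-2-one | O=C(Cc1c(OCc2ccccc2)cc(OCc2ccccc2)c2c(=O)ccoc12)N1C(=O)OC[C@@H]1Cc1ccccc1
F5 | step 8 | (S)-4-benzyl-3-[(2R)-3-[3,4-bis(benzyloxy)phenyl]-2-[5,7-bis(benzyloxy)-4-oxo-4H-chromen-8-yl]-3-oxopropanoyl]-1,3-oxazolidin-2-one | O=c1ccoc2c1c(OCc1ccccc1)cc(OCc1ccccc1)c2[C@@H](C(=O)N1C(=O)OC[C@@H]1Cc1ccccc1)C(=O)c1ccc(OCc2ccccc2)c(OCc2ccccc2)c1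
F6 | step 8 | (S)-4-benzyl-3-[(2R,3R)-3-[3,4-bis(benzyloxy)phenyl]-2-[5,7-bis(benzyloxy)-4-oxo-4H-chromen-8-yl]-3-hydroxypropanoyl]-1,3-oxazolidin-2-one | O=c1ccoc2c1c(OCc1ccccc1)cc(OCc1ccccc1)c2[C@@H](C(=O)N1C(=O)OC[C@@H]1Cc1ccccc1)[C@@H](O)c1ccc(OCc2ccccc2)c(OCc2ccccc2)c1
F7 | step 8 | (S)-4-benzyl-3-[(2R,3R)-3-[3,4-bis(benzyloxy)phenyl]-2-[(2S)-5,7-bis(benzyloxy)-2-[4-(benzyloxy)phenyl]-4-oxochroman-8-yl]-3-hydroxypropanoyl]-1,3-oxazolidin-2-one | O=C1C[C@@H](c2ccc(OCc3ccccc3)cc2)Oc2c1c(OCc1ccccc1)cc(OCc1ccccc1)c2[C@@H](C(=O)N1C(=O)OC[C@@H]1Cc1ccccc1)[C@@H](O)c1ccc(OCc2ccccc2)c(OCc2ccccc2)c1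
F8 | step 9 | (2R,3R)-5,7-bis(benzyloxy)-2-[3,4-bis(benzyloxy)phenyl]-3-[5,7-bis(benzyloxy)-4-oxo-4H-chromen-8-yl]chroman-4-one | O=c1ccoc2c1c(OCc1ccccc1)cc(OCc1ccccc1)c2[C@H]1C(=O)c2c(OCc3ccccc3)cc(OCc3ccccc3)cc2O[C@H]1c1ccc(OCc2ccccc2)c(OCc2ccccc2)c1
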